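## Retrosynthetic overview

1. The target is ent-epicatechin-(4β→8)-epicatechin-4β-ol: upper unit (rings A, C, B) 2S,3S,4R, all-cis; lower unit (rings D, F, E) 2R,3R,4S. The plan rests on ring A. There the pyran oxygen O1 (on C8a) and the interflavan carbon C4 (on C4a) are ortho neighbours, the C5 oxygen sits on the other side of C4a, and C4 is clamped between two 2,6-dioxygenated rings (A and D).
2. Key disconnection: O1–C8a and C4–C4a are cut together. Ring A becomes a 3,5-dioxygenated benzyne, and C4 becomes the carboxyl carbon on C8 of the lower unit. In the forward sense this gives the tetra-ortho-oxygenated 2-hydroxybenzophenone.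
3. Rings D, F and E come intact from (−)-epicatechin. The lower 4β-oxygen is introduced on the monomer with DDQ/H2O and carried as a benzyl ether, because later the exposed, doubly benzylic upper C4–H would compete for DDQ.
4. C3, C2 and ring B arrive as an arylacetylide that adds to the ketone. Semi-hydrogenation and mild acid then close ring C as a 4-aryl-2H-chromene.
5. Ring order: D/F/E (bought), A (aryne) and B (bought), with C the only ring formed. Hydroboration, oxidation to the 3-ketone, a converging asymmetric reduction and hydrogenolysis finish the route.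

Key step: step 9

Remark: in compounds 20–26 the upper-unit centres are mixtures that are erased or converge later, so their SMILES leave those centres open. Rotamers about the C4–C8 interflavan bond are treated as conformers.

## Route

Step 1
Reactants: 1 (−)-epicatechin
Product: 2 5,7,3',4'-tetra-O-benzyl-(−)-epicatechin
Conditions: BnBr (4.2 equiv), K2CO3, DMF, 0 °C to rt, Ar
Reagents that add atoms: benzyl bromide BrCc1ccccc1
Why: Williamson etherification; the four phenols are far more acidic than the secondary 3-OH and are alkylated selectively, and the mild base should leave C2 and C3 untouched.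

Step 2
Reactants: 2 5,7,3',4'-tetra-O-benzyl-(−)-epicatechin
Product: 3 8-bromo-5,7,3',4'-tetra-O-benzylepicatechin
Conditions: NBS (1.0 equiv), CH2Cl2, −45 °C to 0 °C
Reagents that add atoms: N-bromosuccinimide O=C1CCC(=O)N1Br
Why: Electrophilic aromatic bromination; of the two free positions of the phloroglucinol-type ring D, C8 is the one that 5,7-di-O-benzyl flavan-3-ols offer first to one equivalent of NBS in the cold.

Step 3
Reactants: 3 8-bromo-5,7,3',4'-tetra-O-benzylepicatechin
Product: 4 8-bromo-5,7,3',4'-tetra-O-benzyl-4β-hydroxyepicatechin (3α,4β-trans-diol)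
Conditions: DDQ (1.2 equiv), CH2Cl2–H2O, rt
Reagents that add atoms: water O
Why: Benzylic oxidation by hydride abstraction; DDQ should remove hydride from C4, whose cation is stabilised by O1, O5 and O7 of ring D, and water should cap it from the β face, anti to the axial 3-OH and to ring E, which sets the 4β centre.

Step 4
Reactants: 4 8-bromo-5,7,3',4'-tetra-O-benzyl-4β-hydroxyepicatechin
Product: 5 8-bromo-3,4,5,7,3',4'-hexa-O-benzyl-4β-hydroxyepicatechin
Conditions: NaH (3 equiv), BnBr (3 equiv), n-Bu4NI (cat.), THF–DMF, 0 °C to rt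
Reagents that add atoms: benzyl bromide BrCc1ccccc1
Why: Williamson etherification caps both secondary hydroxyls at once under basic conditions, in which the acid-labile C4–O bond and the three stereocentres are safe.

Step 5
Reactants: 5 8-bromo-3,4,5,7,3',4'-hexa-O-benzyl-4β-hydroxyepicatechin
Product: 7 3,4,5,7,3',4'-hexa-O-benzyl-4β-hydroxyepicatechin-8-carboxylic acid, via 8-lithio flavan 6 (not isolated)
Conditions: n-BuLi (1.1 equiv), THF, −78 °C; dry CO2; cold 0.5 M HCl to pH 3–4
Reagents that add atoms: carbon dioxide O=C=O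
Why: Bromine–lithium exchange at −78 °C outruns any attack on the benzyl ethers, and carboxylation of the aryllithium should give the acid after a brief cold acidification that spares the C4 benzyl ether.

Step 6
Reactants: 8 3,5-bis(benzyloxy)phenol
Product: 9 2-bromo-3,5-bis(benzyloxy)phenol
Conditions: NBS (1.0 equiv), i-Pr2NH (10 mol %), CH2Cl2, −78 °C to 0 °C
Reagents that add atoms: N-bromosuccinimide O=C1CCC(=O)N1Br
Why: Amine-mediated ortho-bromination of a phenol; the N-bromoamine is steered by hydrogen bonding to the OH, so C2 should react rather than C4, which is wedged between the two benzyloxy groups.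

Step 7
Reactants: 9 2-bromo-3,5-bis(benzyloxy)phenol
Product: 10 [2-bromo-3,5-bis(benzyloxy)phenoxy]trimethylsilane
Conditions: HMDS (1.5 equiv), THF, 70 °C; evaporation
Reagents that add atoms: hexamethyldisilazane C[Si](C)(C)N[Si](C)(C)C
Why: O-silylation with HMDS gives only a volatile by-product, so the moisture-sensitive silyl ether can be used after evaporation.

Step 8
Reactants: 10 [2-bromo-3,5-bis(benzyloxy)phenoxy]trimethylsilane
Product: 13 3,5-bis(benzyloxy)-2-(trimethylsilyl)phenyl triflate, via aryllithium 11 (not isolated), via lithium 2-silylphenolate 12 (not isolated)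
Conditions: n-BuLi (1.1 equiv), THF, −78 °C; Tf2O (1.2 equiv), −78 °C to 0 °C
Reagents that add atoms: triflic anhydride O=S(=O)(OS(=O)(=O)C(F)(F)F)C(F)(F)F
Why: Bromine–lithium exchange triggers the 1,3 O-to-C silyl shift (retro-Brook rearrangement), driven by formation of the lithium phenolate, which Tf2O then traps.

Step 9
Reactants: 7 3,4,5,7,3',4'-hexa-O-benzyl-4β-hydroxyepicatechin-8-carboxylic acid; 13 3,5-bis(benzyloxy)-2-(trimethylsilyl)phenyl triflate
Product: 16 [2-hydroxy-4,6-bis(benzyloxy)phenyl] (hexa-O-benzyl-4β-hydroxyepicatechin-8-yl) ketone, via aryne 14 (not isolated), via aryl caesium ester 15 (not isolated)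
Conditions: 13 (1.5 equiv), CsF (4 equiv), THF (0.02 M), sealed tube, 125 °C
Reagents that add atoms: none
Why: Fluoride removes the silyl group of 13 and loss of triflate gives aryne 14, whose triple bond is polarised by the adjacent benzyloxy group (the future C5 oxygen), so the carboxylate of 7 should add through oxygen at the remote aryne carbon, the future C8a. The aryl anion 15 then sits on the future C4a, ortho to the benzyloxy group that stabilises it inductively, and attacks its own ester carbonyl in a four-centre acyl shift of the anionic Fries type, ending as the chelated o-acyl phenoxide with O1–C8a and C4–C4a both made. The closest known reaction type is the formal insertion of arynes into the C–O bond of aryl carboxylic acids, which is run hot and dilute in THF so that the intramolecular acyl shift outruns protonation of the aryl anion. No ring is closed and no stereocentre is created; the three centres of 7 are remote and see only non-acidic conditions. Two selectivities are needed: regiochemistry (O to C8a, acyl carbon to C4a), secured by the flanking benzyloxy group, and C-acylation over simple O-arylation, secured by dilution and temperature. The hydrogen-bonded, hindered phenol of 16 should be a poor partner for the excess aryne.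

Step 10
Reactants: 17 3,4-bis(benzyloxy)benzaldehyde
Product: 18 1,2-bis(benzyloxy)-4-ethynylbenzene
Conditions: dimethyl (1-diazo-2-oxopropyl)phosphonate (1.3 equiv), K2CO3 (2 equiv), MeOH–THF, rt
Reagents that add atoms: dimethyl (1-diazo-2-oxopropyl)phosphonate COP(=O)(OC)C(=[N+]=[N-])C(C)=O
Why: Ohira–Bestmann homologation; methanolysis frees the diazomethylphosphonate anion, which olefinates the non-enolisable aldehyde, and loss of nitrogen with a 1,2-hydrogen shift gives the terminal alkyne.

Step 11
Reactants: 18 1,2-bis(benzyloxy)-4-ethynylbenzene; 16 ring-A/ring-D 2-hydroxybenzophenone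
Product: 20 tertiary propargylic alcohol (C4 carries OH and ring A and ring D and the ring-B ethynyl group; both carbinol epimers), via lithium acetylide 19 (not isolated)
Conditions: 18 (4 equiv), n-BuLi (3.8 equiv), THF, −78 °C to 0 °C; then 16, −78 °C to rt; aq NH4Cl (pH 7–8); no acidic silica
Reagents that add atoms: none
Why: 1,2-Addition of a lithium acetylide; the first equivalent deprotonates the phenol, the slim sp nucleophile can reach a carbonyl flanked by four ortho oxygens, nothing is enolisable so the reaction can be pushed by warming, and the new carbinol centre is erased in step 13.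

Step 12
Reactants: 20 tertiary propargylic alcohol
Product: 21 (Z)-allylic alcohol (Z-configured C3=C2 between C4 and ring B)
Conditions: H2 (1 atm), Pd/CaCO3 poisoned with Pb(OAc)2, quinoline, EtOAc, rt
Reagents that add atoms: none
Why: Lindlar-type semi-hydrogenation; syn delivery of hydrogen on poisoned palladium should stop at the Z-alkene, leave the aryl benzyl ethers alone, and keep the acid-sensitive carbinol in a basic medium.

Step 13
Reactants: 21 (Z)-allylic alcohol
Product: 23 4-aryl-2H-chromene (perbenzylated flav-3-ene carrying the lower unit at C4; both C2 epimers), via o-quinone methide 22 (not isolated)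
Conditions: PPTS (10 mol %), 4 Å MS, CH2Cl2, 0 °C
Reagents that add atoms: none
Why: Acid-catalysed cyclodehydration of a 2-(1-hydroxyallyl)phenol; the tertiary carbinol between two trioxygenated rings ionises under far weaker acid than the secondary C4 benzyl ether of the lower unit, the delocalised cation and its conjugate base 22 lose the alkene geometry by rotation, and O1 closes on C2 (oxa-6π closure) to form ring C, the lack of control at C2 being harmless because step 16 converges.

Step 14
Reactants: 23 4-aryl-2H-chromene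
Product: 25 2,3-trans-3,4-trans 4-arylflavan-3-ol (rings B and D cis; 2S and 2R series), via C3 borane 24 (not isolated)
Conditions: BH3·THF (5 equiv), THF, 0 °C to rt; 3 M NaOH, 30 % H2O2, 0 °C to rt
Reagents that add atoms: hydrogen peroxide OO
Why: Hydroboration–oxidation; boron goes to the less substituted C3 and hydrogen to the diaryl-bearing C4, syn and on the face anti to ring B, and the oxidation retains configuration, so each C2 epimer should give one alcohol.

Step 15
Reactants: 25 2,3-trans-3,4-trans 4-arylflavan-3-ol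
Product: 26 2,4-diarylchroman-3-one (perbenzylated; C2 and C4 labile)
Conditions: Dess–Martin periodinane (1.5 equiv), NaHCO3, CH2Cl2, 0 °C to rt
Reagents that add atoms: none
Why: Dess–Martin oxidation is the standard neutral way from benzylated flavan-3-ols to flavan-3-ones, and the buffer protects the C4 benzyl ether of the lower unit from the acetic acid released.

Step 16
Reactants: 26 2,4-diarylchroman-3-one
Product: 27 deca-O-benzyl ent-epicatechin-(4β→8)-epicatechin-4β-ol (upper unit 2β,3β,4β all-cis with free 3-OH)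
Conditions: RuCl(p-cymene)(TsDPEN) (5 mol %, enantiomer giving the 3S alcohol), HCO2H (5 equiv), Et3N (8 equiv), CH2Cl2, 35 °C, Ar
Reagents that add atoms: none
Why: Proposed new method: both α-carbons of 26 (C2 benzylic and α-oxygenated, C4 doubly benzylic) should enolise in the amine-rich formate medium, so the C2/C4 stereoisomers interconvert, while the Ru–H/N–H species can reach the carbonyl only in a 2,4-cis isomer and only from the face anti to both aryl groups, which places 3-OH cis to both. The chosen ligand enantiomer is expected to select the 2β,4β isomer by turning the bulky C4 side away from the cymene and the C2 aryl/ether side towards it, where the aryl group of an aryl ketone lies, giving 3S and with it 2S and 4R. The closest known reaction type is Noyori–Ikariya transfer hydrogenation with dynamic kinetic resolution of cyclic ketones with a single labile α-aryl or α-alkoxy centre, not yet shown with two labile centres flanking a chroman-3-one.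

Step 17
Reactants: 27 deca-O-benzyl ent-epicatechin-(4β→8)-epicatechin-4β-ol
Product: 28 ent-epicatechin-(4β→8)-epicatechin-4β-ol (target)
Conditions: H2 (1 atm), Pd(OH)2/C, THF–H2O (9:1), rt, stopped at the calculated uptake; filtration under Ar, lyophilisation
Reagents that add atoms: none
Why: Catalytic hydrogenolysis; the ten unhindered O–CH2Ph bonds should be cleaved faster than the crowded secondary ring C4–O bond in a strictly neutral, alcohol-free medium, which also keeps the acid-sensitive flavan-3,4-diol from ionising and leaves all six stereocentres untouched.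

## Compound list

1 | (−)-epicatechin (2R,3R) | Oc1cc(O)c2c(c1)O[C@H](c1ccc(O)c(O)c1)[C@H](O)C2 | starting material
2 | 5,7,3',4'-tetra-O-benzyl-(−)-epicatechin | O(Cc1ccccc1)c1cc(OCc3ccccc3)c2c(c1)O[C@H](c1ccc(OCc3ccccc3)c(OCc3ccccc3)c1)[C@H](O)C2 | intermediate
3 | 8-bromo-5,7,3',4'-tetra-O-benzylepicatechin | Brc1c(OCc3ccccc3)cc(OCc3ccccc3)c2c1O[C@H](c1ccc(OCc3ccccc3)c(OCc3ccccc3)c1)[C@H](O)C2 | intermediate
4 | 8-bromo-5,7,3',4'-tetra-O-benzyl-4β-hydroxyepicatechin | Brc1c(OCc3ccccc3)cc(OCc3ccccc3)c2c1O[C@H](c1ccc(OCc3ccccc3)c(OCc3ccccc3)c1)[C@H](O)[C@H]2O | intermediate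
5 | 8-bromo-3,4,5,7,3',4'-hexa-O-benzyl-4β-hydroxyepicatechin | Brc1c(OCc3ccccc3)cc(OCc3ccccc3)c2c1O[C@H](c1ccc(OCc3ccccc3)c(OCc3ccccc3)c1)[C@H](OCc1ccccc1)[C@H]2OCc1ccccc1 | intermediate
6 | 8-lithio-3,4,5,7,3',4'-hexa-O-benzyl-4β-hydroxyepicatechin | [Li]c1c(OCc3ccccc3)cc(OCc3ccccc3)c2c1O[C@H](c1ccc(OCc3ccccc3)c(OCc3ccccc3)c1)[C@H](OCc1ccccc1)[C@H]2OCc1ccccc1 | intermediate
7 | 3,4,5,7,3',4'-hexa-O-benzyl-4β-hydroxyepicatechin-8-carboxylic acid | OC(=O)c1c(OCc3ccccc3)cc(OCc3ccccc3)c2c1O[C@H](c1ccc(OCc3ccccc3)c(OCc3ccccc3)c1)[C@H](OCc1ccccc1)[C@H]2OCc1ccccc1 | intermediate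
8 | 3,5-bis(benzyloxy)phenol | Oc1cc(OCc2ccccc2)cc(OCc2ccccc2)c1 | starting material
9 | 2-bromo-3,5-bis(benzyloxy)phenol | Oc1cc(OCc2ccccc2)cc(OCc2ccccc2)c1Br | intermediate
10 | [2-bromo-3,5-bis(benzyloxy)phenoxy]trimethylsilane | C[Si](C)(C)Oc1cc(OCc2ccccc2)cc(OCc2ccccc2)c1Br | intermediate
11 | [3,5-bis(benzyloxy)-2-lithiophenoxy]trimethylsilane | C[Si](C)(C)Oc1cc(OCc2ccccc2)cc(OCc2ccccc2)c1[Li] | intermediate
12 | lithium 3,5-bis(benzyloxy)-2-(trimethylsilyl)phenolate | [Li]Oc1cc(OCc2ccccc2)cc(OCc2ccccc2)c1[Si](C)(C)C | intermediate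
13 | 3,5-bis(benzyloxy)-2-(trimethylsilyl)phenyl triflate | C[Si](C)(C)c1c(OCc2ccccc2)cc(OCc2ccccc2)cc1OS(=O)(=O)C(F)(F)F | intermediate
14 | 3,5-bis(benzyloxy)benzyne (1,2-didehydro) | C1#CC(OCc2ccccc2)=CC(OCc2ccccc2)=C1 | intermediate
15 | 2-caesio-3,5-bis(benzyloxy)phenyl ester of acid 7 | [Cs]c1c(OCc3ccccc3)cc(OCc3ccccc3)cc1OC(=O)c1c(OCc3ccccc3)cc(OCc3ccccc3)c2c1O[C@H](c1ccc(OCc3ccccc3)c(OCc3ccccc3)c1)[C@H](OCc1ccccc1)[C@H]2OCc1ccccc1 | intermediate
16 | [2-hydroxy-4,6-bis(benzyloxy)phenyl] (hexa-O-benzyl-4β-hydroxyepicatechin-8-yl) ketone | Oc1cc(OCc3ccccc3)cc(OCc3ccccc3)c1C(=O)c1c(OCc3ccccc3)cc(OCc3ccccc3)c2c1O[C@H](c1ccc(OCc3ccccc3)c(OCc3ccccc3)c1)[C@H](OCc1ccccc1)[C@H]2OCc1ccccc1 | intermediate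
17 | 3,4-bis(benzyloxy)benzaldehyde | O=Cc1ccc(OCc2ccccc2)c(OCc2ccccc2)c1 | starting material
18 | 1,2-bis(benzyloxy)-4-ethynylbenzene | C#Cc1ccc(OCc2ccccc2)c(OCc2ccccc2)c1 | intermediate
19 | lithium [3,4-bis(benzyloxy)phenyl]acetylide | [Li]C#Cc1ccc(OCc2ccccc2)c(OCc2ccccc2)c1 | intermediate
20 | tertiary propargylic alcohol, both carbinol epimers | Oc1cc(OCc3ccccc3)cc(OCc3ccccc3)c1C(O)(C#Cc1ccc(OCc3ccccc3)c(OCc3ccccc3)c1)c1c(OCc3ccccc3)cc(OCc3ccccc3)c2c1O[C@H](c1ccc(OCc3ccccc3)c(OCc3ccccc3)c1)[C@H](OCc1ccccc1)[C@H]2OCc1ccccc1 | intermediate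
21 | (Z)-allylic alcohol, both carbinol epimers | Oc1cc(OCc3ccccc3)cc(OCc3ccccc3)c1C(O)(/C=C\c1ccc(OCc3ccccc3)c(OCc3ccccc3)c1)c1c(OCc3ccccc3)cc(OCc3ccccc3)c2c1O[C@H](c1ccc(OCc3ccccc3)c(OCc3ccccc3)c1)[C@H](OCc1ccccc1)[C@H]2OCc1ccccc1 | intermediate
22 | styryl-substituted o-quinone methide of ring A, alkene geometries mobile | O=C1C=C(OCc3ccccc3)C=C(OCc3ccccc3)C1=C(C=Cc1ccc(OCc3ccccc3)c(OCc3ccccc3)c1)c1c(OCc3ccccc3)cc(OCc3ccccc3)c2c1O[C@H](c1ccc(OCc3ccccc3)c(OCc3ccccc3)c1)[C@H](OCc1ccccc1)[C@H]2OCc1ccccc1 | intermediate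
23 | 4-aryl-2H-chromene (flav-3-ene), both C2 epimers | O(Cc1ccccc1)c1cc(OCc3ccccc3)c2c(c1)OC(c1ccc(OCc3ccccc3)c(OCc3ccccc3)c1)C=C2c1c(OCc3ccccc3)cc(OCc3ccccc3)c2c1O[C@H](c1ccc(OCc3ccccc3)c(OCc3ccccc3)c1)[C@H](OCc1ccccc1)[C@H]2OCc1ccccc1 | intermediate
24 | C3 borane, B trans to ring B and trans to ring D, both series | O(Cc1ccccc1)c1cc(OCc3ccccc3)c2c(c1)OC(c1ccc(OCc3ccccc3)c(OCc3ccccc3)c1)C(B)C2c1c(OCc3ccccc3)cc(OCc3ccccc3)c2c1O[C@H](c1ccc(OCc3ccccc3)c(OCc3ccccc3)c1)[C@H](OCc1ccccc1)[C@H]2OCc1ccccc1 | intermediate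
25 | 2,3-trans-3,4-trans 4-arylflavan-3-ol, 2S and 2R series | O(Cc1ccccc1)c1cc(OCc3ccccc3)c2c(c1)OC(c1ccc(OCc3ccccc3)c(OCc3ccccc3)c1)C(O)C2c1c(OCc3ccccc3)cc(OCc3ccccc3)c2c1O[C@H](c1ccc(OCc3ccccc3)c(OCc3ccccc3)c1)[C@H](OCc1ccccc1)[C@H]2OCc1ccccc1 | intermediate
26 | 2,4-diarylchroman-3-one, C2 and C4 labile | O(Cc1ccccc1)c1cc(OCc3ccccc3)c2c(c1)OC(c1ccc(OCc3ccccc3)c(OCc3ccccc3)c1)C(=O)C2c1c(OCc3ccccc3)cc(OCc3ccccc3)c2c1O[C@H](c1ccc(OCc3ccccc3)c(OCc3ccccc3)c1)[C@H](OCc1ccccc1)[C@H]2OCc1ccccc1 | intermediate
27 | deca-O-benzyl ent-epicatechin-(4β→8)-epicatechin-4β-ol, upper 3-OH free | O(Cc1ccccc1)c1cc(OCc3ccccc3)c2c(c1)O[C@@H](c1ccc(OCc3ccccc3)c(OCc3ccccc3)c1)[C@@H](O)[C@H]2c1c(OCc3ccccc3)cc(OCc3ccccc3)c2c1O[C@H](c1ccc(OCc3ccccc3)c(OCc3ccccc3)c1)[C@H](OCc1ccccc1)[C@H]2OCc1ccccc1 | intermediate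
28 | ent-epicatechin-(4β→8)-epicatechin-4β-ol (CNP0114173.1) | Oc1cc(O)c2c(c1)O[C@@H](c1ccc(O)c(O)c1)[C@@H](O)[C@H]2c1c(O)cc(O)c2c1O[C@H](c1ccc(O)c(O)c1)[C@H](O)[C@H]2O | target

## Step count and risks

Total step count: 17. Longest linear sequence: 13 steps (1 to 28 through steps 1–5, 9 and 11–17).

**Steps most likely to fail**

1. **Step 16 (converging transfer hydrogenation).**
   - What may go wrong: epimerisation at the crowded C4 may be slower than reduction, so the 2R series would be reduced as it stands. The catalyst may show a weak facial preference on a ketone with no aryl group directly on the carbonyl. Hydride transfer to the flanked carbonyl may stall.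
   - Fallback, from 25 back to 27, all by known chemistry: the two diastereomers of 25 are separated by chromatography. The 2S-series alcohol, the 2β,4β-diaryl-3α-ol F1, is oxidised alone with Dess–Martin periodinane/NaHCO3 to the configurationally defined 2β,4β-diaryl ketone F2. F2 is reduced at once with LiBH(s-Bu)3 in THF at −78 °C. The bulky hydride approaches anti to both aryl groups, as in the familiar trans-to-cis inversion of flavan-3-ols, and gives 27.
   - Recycling: the 2R-series alcohol can be oxidised, equilibrated with DBU as part of 26, reduced in the same way and separated again.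

2. **Step 9 (aryne insertion).**
   - What may go wrong: the aryl anion may be protonated before the acyl shift, giving plain O-arylation. Acyl transfer to a carbonyl shielded by two ortho oxygens may be too slow. The electron-rich acid may lose CO2 at 125 °C. The product phenoxide may be arylated a second time.
   - Fallback, from 5 back to 16, which replaces the aryne by acylation of an aryllithium: commercial 2,4,6-trihydroxybenzoic acid is condensed with acetone (TFA/TFAA) to 5,7-dihydroxy-2,2-dimethyl-4H-1,3-benzodioxin-4-one F3. F3 is benzylated (BnBr, K2CO3, DMF) to the 5,7-bis(benzyloxy) dioxinone F4.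
   - Return to the route: the aryllithium 6, generated from 5 as in step 5, is added to F4 in THF at −78 °C. The tetrahedral adduct collapses with loss of the acetonide carbon unit to the phenoxide of 16, whose charge protects the ketone from a second addition.

3. **Step 11 (acetylide addition).**
   - What may go wrong: the phenoxide formed first pushes electron density into a carbonyl already screened by four ortho oxygens, so the addition may stall or revert on warming.
   - Fallback, from 16 back to 20, which removes the anionic deactivation: the phenol is masked as its allyl ether (allyl bromide, K2CO3, DMF) to give the O-allyl benzophenone F5. Acetylide 19 is added to this neutral ketone to give the O-allyl propargylic alcohol F6. The allyl group is then transferred to morpholine with Pd(PPh3)4 in THF at rt under neutral conditions, which returns 20.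

## Further compounds

F1 | step 16 | 2S-series 2β,4β-diaryl-3α-ol (single diastereomer of 25) | O(Cc1ccccc1)c1cc(OCc3ccccc3)c2c(c1)O[C@@H](c1ccc(OCc3ccccc3)c(OCc3ccccc3)c1)[C@H](O)[C@H]2c1c(OCc3ccccc3)cc(OCc3ccccc3)c2c1O[C@H](c1ccc(OCc3ccccc3)c(OCc3ccccc3)c1)[C@H](OCc1ccccc1)[C@H]2OCc1ccccc1
F2 | step 16 | 2β,4β-diarylchroman-3-one (single diastereomer of 26) | O(Cc1ccccc1)c1cc(OCc3ccccc3)c2c(c1)O[C@@H](c1ccc(OCc3ccccc3)c(OCc3ccccc3)c1)C(=O)[C@H]2c1c(OCc3ccccc3)cc(OCc3ccccc3)c2c1O[C@H](c1ccc(OCc3ccccc3)c(OCc3ccccc3)c1)[C@H](OCc1ccccc1)[C@H]2OCc1ccccc1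
F3 | step 9 | 5,7-dihydroxy-2,2-dimethyl-4H-1,3-benzodioxin-4-one | CC1(C)OC(=O)c2c(O)cc(O)cc2O1
F4 | step 9 | 5,7-bis(benzyloxy)-2,2-dimethyl-4H-1,3-benzodioxin-4-one | CC1(C)OC(=O)c2c(OCc3ccccc3)cc(OCc3ccccc3)cc2O1
F5 | step 11 | O-allyl ether of benzophenone 16 | C=CCOc1cc(OCc3ccccc3)cc(OCc3ccccc3)c1C(=O)c1c(OCc3ccccc3)cc(OCc3ccccc3)c2c1O[C@H](c1ccc(OCc3ccccc3)c(OCc3ccccc3)c1)[C@H](OCc1ccccc1)[C@H]2OCc1ccccc1
F6 | step 11 | O-allyl ether of propargylic alcohol 20, both carbinol epimers | C=CCOc1cc(OCc3ccccc3)cc(OCc3ccccc3)c1C(O)(C#Cc1ccc(OCc3ccccc3)c(OCc3ccccc3)c1)c1c(OCc3ccccc3)cc(OCc3ccccc3)c2c1O[C@H](c1ccc(OCc3ccccc3)c(OCc3ccccc3)c1)[C@H](OCc1ccccc1)[C@H]2OCc1ccccc1
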